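Plan (carotenoid numbering: ring C1 = CMe2, C2 = CH2, C3 = CHOH, C4=C5(Me), C6 = CH bearing the chain; the target is the C2-symmetric (3R,6R,3'R,6'R) diol, O and chain trans on each ring)
1. Retrosynthesis: cut C11=C12 and C11'=C12' (two-directional double Wittig, C15 + C10 + C15), then C9=C10 (Horner–Wadsworth–Emmons), then C7=C8 (cross-metathesis), and last the ring bond C5–C6.
2. Enabling feature: in each ring the trisubstituted C4=C5 alkene is bonded to the tertiary allylic carbon C6, which carries H and an alkenyl group (C7=C8). An alkenyl–CH(vinyl) unit is the retron of a 6-exo Heck cyclisation of a (Z)-alkenyl iodide (C5) onto an allylsilane (C6=C7–C8–Si).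
3. Forward: acyclic C1–C8 chain from a 3,3-dimethylpentenoate; the ring is closed once, in the C10 ring fragment that supplies both rings, and no ring is formed afterwards; then C13 enone, C15 aldehyde, and union of two C15 units with the C10 bis-ylide.
4. Stereochemistry: C3 from Noyori transfer hydrogenation of an ynone; C6 in the Heck cyclisation (chiral diphosphine plus the C3 centre); position and geometry of C4=C5 from the alkenyl iodide; chain E-alkenes from metathesis, olefination and thermal equilibration.

Key step: step 7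

Assumption: in step 7 one enantiomer of the BINAP palladium catalyst is taken as the matched partner of the (4R) substrate for forming the (1R,4R) ring; that enantiomer, not assigned in advance, is the one used.

Step 1
Reactants: 1 methyl 3,3-dimethylpent-4-enoate
Product: 2 N-methoxy-N,3,3-trimethylpent-4-enamide
Conditions: MeNH(OMe)·HCl, iPrMgCl, THF, −20 °C to 0 °C
Reagents that add atoms: N,O-dimethylhydroxylamine hydrochloride, CNOC.Cl
Why: Weinreb amide formation, in which the chloromagnesium amide made in the flask acylates on the unhindered methyl ester and the chelated product does not react further.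

Step 2
Reactants: 2 N-methoxy-N,3,3-trimethylpent-4-enamide; 3 prop-1-yn-1-ylmagnesium bromide
Product: 4 6,6-dimethyloct-7-en-2-yn-4-one
Conditions: THF, 0 °C; then aq NH4Cl
Reagents that add atoms: none
Why: Weinreb ketone synthesis, in which the alkynyl Grignard reagent adds once because the magnesium chelate survives until work-up, so the ynone should form without tertiary alcohol.

Step 3
Reactants: 4 6,6-dimethyloct-7-en-2-yn-4-one
Product: 5 (4R)-6,6-dimethyloct-7-en-2-yn-4-ol
Conditions: RuCl[(R,R)-TsDPEN](p-cymene) (1 mol %), iPrOH, rt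
Reagents that add atoms: none
Why: Noyori asymmetric transfer hydrogenation of an alkynyl ketone, in which the (R,R) ruthenium hydride places the alkynyl group next to the arene ligand and so should set the (4R) carbinol (the future C3), leaving alkyne and terminal alkene untouched.

Step 4
Reactants: 5 (4R)-6,6-dimethyloct-7-en-2-yn-4-ol
Product: 7 (2Z,4R)-2-iodo-6,6-dimethylocta-2,7-dien-4-ol, via cyclic alkenylalanate 6 (not isolated)
Conditions: NaAlH2(OCH2CH2OMe)2, THF, 0 °C to rt; then I2, THF, −78 °C
Reagents that add atoms: iodine, I-I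
Why: alkoxide-directed trans-hydroalumination of the propargylic alcohol puts aluminium on the distal alkyne carbon inside a five-membered ring, and iodinolysis with retention should give the (Z)-iodoalkene with iodine cis to the carbinol carbon, as the ring closure requires; the carbinol centre is not touched.

Step 5
Reactants: 7 (2Z,4R)-2-iodo-6,6-dimethylocta-2,7-dien-4-ol
Product: 8 tert-butyl{[(2Z,4R)-2-iodo-6,6-dimethylocta-2,7-dien-4-yl]oxy}dimethylsilane
Conditions: TBSCl, imidazole, DMF, rt
Reagents that add atoms: tert-butyl(chloro)dimethylsilane, CC(C)(C)[Si](C)(C)Cl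
Why: standard silylation of a secondary allylic alcohol, which protects the oxygen through the palladium, ruthenium and base steps and gives it steric bulk for the cyclisation.

Step 6
Reactants: 8 tert-butyl{[(2Z,4R)-2-iodo-6,6-dimethylocta-2,7-dien-4-yl]oxy}dimethylsilane; 9 trimethyl(prop-2-en-1-yl)silane
Product: 10 tert-butyl{[(2Z,4R,7E)-2-iodo-6,6-dimethyl-9-(trimethylsilyl)nona-2,7-dien-4-yl]oxy}dimethylsilane
Conditions: 9 (4 equiv), second-generation Grubbs catalyst RuCl2(=CHPh)(PCy3)(H2IMes) (5 mol %), CH2Cl2, 40 °C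
Reagents that add atoms: none
Why: olefin cross-metathesis, in which the vinyl group next to the quaternary carbon does not homodimerise and should couple with the excess of the reactive allylsilane to the E-alkene, the trisubstituted iodoalkene being inert to the ruthenium carbene.

Step 7
Reactants: 10 tert-butyl{[(2Z,4R,7E)-2-iodo-6,6-dimethyl-9-(trimethylsilyl)nona-2,7-dien-4-yl]oxy}dimethylsilane
Product: 11 tert-butyl{[(1R,4R)-4-ethenyl-3,5,5-trimethylcyclohex-2-en-1-yl]oxy}dimethylsilane
Conditions: Pd2(dba)3·CHCl3 (5 mol %), BINAP (12 mol %, enantiomer matched to the required C6 configuration), Ag3PO4 (1.1 equiv), DMF, 75 °C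
Reagents that add atoms: none
Why: Zerovalent palladium inserts into the alkenyl C–I bond with retention of the Z geometry, Ag3PO4 removes iodide to give a cationic alkenylpalladium–BINAP species, and this adds syn across the E-allylsilane with carbon going to the proximal alkene carbon, so that the C5–C6 bond closes the six-membered ring and palladium ends on the exocyclic C7. The closure is a 6-exo-trig carbopalladation, favoured over the 7-endo mode by the three-atom tether and by the gem-dimethyl group at C1, which holds the reacting ends together. β-Silyl elimination, assisted by the silver salt, then releases the vinyl group at C6 and returns zerovalent palladium, and because it should outrun β-hydride elimination from the cationic alkylpalladium, no hydride is taken from C6 and the new stereocentre is kept. The closest known reaction type is the silane-terminated intramolecular asymmetric Heck reaction of aryl and alkenyl iodides with allylsilanes, which gives six-membered rings with a vinyl-bearing tertiary stereocentre. The configuration at C6 should be set in the carbopalladation by the chiral diphosphine, which selects the alkene face, acting together with the C3 centre, whose silyloxy group can sit pseudo-equatorial in a chair-like transition state so that the vinyl group enters trans to oxygen. The step needs exo regiochemistry, silyl in preference to hydride elimination and face selectivity, and it fixes the ring double bond at C4=C5 from the position of the iodide, which avoids the double-bond isomers that cationic cyclisation of this end group gives.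

Step 8
Reactants: 11 tert-butyl{[(1R,4R)-4-ethenyl-3,5,5-trimethylcyclohex-2-en-1-yl]oxy}dimethylsilane; 12 but-3-en-2-one
Product: 13 (3E)-4-[(1R,4R)-4-{[tert-butyl(dimethyl)silyl]oxy}-2,6,6-trimethylcyclohex-2-en-1-yl]but-3-en-2-one
Conditions: 12 (5 equiv), second-generation Hoveyda–Grubbs catalyst RuCl2(=CH-C6H4-2-OiPr)(H2IMes) (5 mol %), CH2Cl2, 40 °C
Reagents that add atoms: none
Why: olefin cross-metathesis of the monosubstituted vinyl group with the electron-poor enone partner, which should give the E-enone (C7=C8) while the hindered trisubstituted ring alkene stays out.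

Step 9
Reactants: 13 (3E)-4-[(1R,4R)-4-{[tert-butyl(dimethyl)silyl]oxy}-2,6,6-trimethylcyclohex-2-en-1-yl]but-3-en-2-one; 14 diethyl (cyanomethyl)phosphonate
Product: 16 (2E,4E)-5-[(1R,4R)-4-{[tert-butyl(dimethyl)silyl]oxy}-2,6,6-trimethylcyclohex-2-en-1-yl]-3-methylpenta-2,4-dienenitrile, via sodium phosphonate carbanion 15 (not isolated)
Conditions: 14, NaH, THF, 0 °C; then 13, 0 °C to rt; chromatography
Reagents that add atoms: none
Why: Horner–Wadsworth–Emmons olefination of the methyl ketone, which should give mainly the (2E) nitrile (C9=C10), the minor (2Z) isomer being removed by chromatography; the weakly basic phosphonate anion should leave the C6–H alone.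

Step 10
Reactants: 16 (2E,4E)-5-[(1R,4R)-4-{[tert-butyl(dimethyl)silyl]oxy}-2,6,6-trimethylcyclohex-2-en-1-yl]-3-methylpenta-2,4-dienenitrile
Product: 18 (2E,4E)-5-[(1R,4R)-4-{[tert-butyl(dimethyl)silyl]oxy}-2,6,6-trimethylcyclohex-2-en-1-yl]-3-methylpenta-2,4-dienal, via N-aluminoimine 17 (not isolated)
Conditions: iBu2AlH, CH2Cl2, −78 °C; then wet silica gel, 0 °C
Reagents that add atoms: water, O
Why: partial reduction of a nitrile with iBu2AlH, which stops at the N-aluminoimine; mild hydrolysis should then give the dienal without loss of the silyl ether.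

Step 11
Reactants: 19 (2E,4E,6E)-2,7-dimethylocta-2,4,6-trienedial
Product: 20 (2E,4E,6E)-2,7-dimethylocta-2,4,6-triene-1,8-diol
Conditions: NaBH4, MeOH/THF, 0 °C
Reagents that add atoms: none
Why: 1,2-reduction of both conjugated aldehydes with NaBH4, which should leave the triene geometry unchanged.

Step 12
Reactants: 20 (2E,4E,6E)-2,7-dimethylocta-2,4,6-triene-1,8-diol
Product: 21 [(2E,4E,6E)-2,7-dimethylocta-2,4,6-triene-1,8-diyl]bis(triphenylphosphonium) dibromide
Conditions: PPh3·HBr (2.1 equiv), MeOH, rt
Reagents that add atoms: triphenylphosphine hydrobromide, [Br-].c1ccccc1[PH+](c1ccccc1)c1ccccc1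
Why: phosphonium salt formation from an allylic alcohol, in which each primary allylic alcohol ionises under the acidic conditions and is captured by triphenylphosphine.

Step 13
Reactants: 18 (2E,4E)-5-[(1R,4R)-4-{[tert-butyl(dimethyl)silyl]oxy}-2,6,6-trimethylcyclohex-2-en-1-yl]-3-methylpenta-2,4-dienal (2.1 equiv); 21 [(2E,4E,6E)-2,7-dimethylocta-2,4,6-triene-1,8-diyl]bis(triphenylphosphonium) dibromide
Product: 23 (3R,6R,3'R,6'R)-3,3'-bis{[tert-butyl(dimethyl)silyl]oxy}-ε,ε-carotene, via bis-ylide 22 (not isolated)
Conditions: NaOMe, MeOH/CH2Cl2, 0 °C to rt; then heptane, reflux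
Reagents that add atoms: none
Why: two-directional double Wittig olefination, which forms C11=C12 and C11'=C12' on both ends of the C10 unit; Z-isomers at these disubstituted bonds should equilibrate thermally to the all-E polyene, as is usual for carotenoids.

Step 14
Reactants: 23 (3R,6R,3'R,6'R)-3,3'-bis{[tert-butyl(dimethyl)silyl]oxy}-ε,ε-carotene
Product: 24 (3R,6R,3'R,6'R)-ε,ε-carotene-3,3'-diol
Conditions: Bu4NF, THF, 0 °C to rt
Reagents that add atoms: none
Why: fluoride-mediated desilylation, which should free both allylic alcohols under non-acidic conditions that spare the polyene and the ionisable allylic C3–O bonds.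

Compound list
1 | methyl 3,3-dimethylpent-4-enoate | COC(=O)CC(C)(C)C=C | starting material
2 | N-methoxy-N,3,3-trimethylpent-4-enamide | CON(C)C(=O)CC(C)(C)C=C | intermediate
3 | prop-1-yn-1-ylmagnesium bromide | CC#C[Mg]Br | starting material
4 | 6,6-dimethyloct-7-en-2-yn-4-one | CC#CC(=O)CC(C)(C)C=C | intermediate
5 | (4R)-6,6-dimethyloct-7-en-2-yn-4-ol | CC#C[C@H](O)CC(C)(C)C=C | intermediate
6 | sodium (5R)-5-(2,2-dimethylbut-3-en-1-yl)-2,2-bis(2-methoxyethoxy)-3-methyl-2,5-dihydro-1,2-oxaluminol-2-uide (cyclic alkenylalanate) | [Na+].CC1=C[C@@H](CC(C)(C)C=C)O[Al-]1(OCCOC)OCCOC | intermediate (not isolated)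
7 | (2Z,4R)-2-iodo-6,6-dimethylocta-2,7-dien-4-ol | C/C(I)=C/[C@H](O)CC(C)(C)C=C | intermediate
8 | tert-butyl{[(2Z,4R)-2-iodo-6,6-dimethylocta-2,7-dien-4-yl]oxy}dimethylsilane | C/C(I)=C/[C@H](O[Si](C)(C)C(C)(C)C)CC(C)(C)C=C | intermediate
9 | trimethyl(prop-2-en-1-yl)silane | C=CC[Si](C)(C)C | starting material
10 | tert-butyl{[(2Z,4R,7E)-2-iodo-6,6-dimethyl-9-(trimethylsilyl)nona-2,7-dien-4-yl]oxy}dimethylsilane | C/C(I)=C/[C@H](O[Si](C)(C)C(C)(C)C)CC(C)(C)/C=C/C[Si](C)(C)C | intermediate
11 | tert-butyl{[(1R,4R)-4-ethenyl-3,5,5-trimethylcyclohex-2-en-1-yl]oxy}dimethylsilane | CC1=C[C@H](O[Si](C)(C)C(C)(C)C)CC(C)(C)[C@H]1C=C | intermediate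
12 | but-3-en-2-one | CC(=O)C=C | starting material
13 | (3E)-4-[(1R,4R)-4-{[tert-butyl(dimethyl)silyl]oxy}-2,6,6-trimethylcyclohex-2-en-1-yl]but-3-en-2-one | CC1=C[C@H](O[Si](C)(C)C(C)(C)C)CC(C)(C)[C@H]1/C=C/C(C)=O | intermediate
14 | diethyl (cyanomethyl)phosphonate | CCOP(=O)(CC#N)OCC | starting material
15 | sodium cyano(diethoxyphosphoryl)methanide | [Na+].CCOP(=O)([CH-]C#N)OCC | intermediate (not isolated)
16 | (2E,4E)-5-[(1R,4R)-4-{[tert-butyl(dimethyl)silyl]oxy}-2,6,6-trimethylcyclohex-2-en-1-yl]-3-methylpenta-2,4-dienenitrile | CC1=C[C@H](O[Si](C)(C)C(C)(C)C)CC(C)(C)[C@H]1/C=C/C(C)=C/C#N | intermediate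
17 | (2E,4E)-N-[bis(2-methylpropyl)alumanyl]-5-[(1R,4R)-4-{[tert-butyl(dimethyl)silyl]oxy}-2,6,6-trimethylcyclohex-2-en-1-yl]-3-methylpenta-2,4-dien-1-imine | CC1=C[C@H](O[Si](C)(C)C(C)(C)C)CC(C)(C)[C@H]1/C=C/C(C)=C/C=N[Al](CC(C)C)CC(C)C | intermediate (not isolated)
18 | (2E,4E)-5-[(1R,4R)-4-{[tert-butyl(dimethyl)silyl]oxy}-2,6,6-trimethylcyclohex-2-en-1-yl]-3-methylpenta-2,4-dienal | CC1=C[C@H](O[Si](C)(C)C(C)(C)C)CC(C)(C)[C@H]1/C=C/C(C)=C/C=O | intermediate
19 | (2E,4E,6E)-2,7-dimethylocta-2,4,6-trienedial | O=C/C(C)=C/C=C/C=C(C)/C=O | starting material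
20 | (2E,4E,6E)-2,7-dimethylocta-2,4,6-triene-1,8-diol | OC/C(C)=C/C=C/C=C(C)/CO | intermediate
21 | [(2E,4E,6E)-2,7-dimethylocta-2,4,6-triene-1,8-diyl]bis(triphenylphosphonium) dibromide | [Br-].[Br-].c1ccccc1[P+](c1ccccc1)(c1ccccc1)C/C(C)=C/C=C/C=C(C)/C[P+](c1ccccc1)(c1ccccc1)c1ccccc1 | intermediate
22 | [(2E,4E,6E)-2,7-dimethylocta-2,4,6-triene-1,8-diylidene]bis(triphenylphosphorane) (bis-ylide) | c1ccccc1P(c1ccccc1)(c1ccccc1)=C/C(C)=C/C=C/C=C(C)/C=P(c1ccccc1)(c1ccccc1)c1ccccc1 | intermediate (not isolated)
23 | (3R,6R,3'R,6'R)-3,3'-bis{[tert-butyl(dimethyl)silyl]oxy}-ε,ε-carotene | CC1=C[C@H](O[Si](C)(C)C(C)(C)C)CC(C)(C)[C@H]1/C=C/C(C)=C/C=C/C(C)=C/C=C/C=C(C)/C=C/C=C(C)/C=C/[C@H]1C(C)=C[C@H](O[Si](C)(C)C(C)(C)C)CC1(C)C | intermediate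
24 | (3R,6R,3'R,6'R)-ε,ε-carotene-3,3'-diol, all-E | CC1=C[C@H](O)CC(C)(C)[C@H]1/C=C/C(C)=C/C=C/C(C)=C/C=C/C=C(C)/C=C/C=C(C)/C=C/[C@H]1C(C)=C[C@H](O)CC1(C)C | target

Total steps: 14. Longest linear sequence: 12 steps (steps 1 to 10, then 13 and 14); steps 11 and 12 form the short C10 branch.

Steps most likely to fail

Step 7. What may go wrong is poor facial selectivity in the carbopalladation if the chiral ligand and the resident C3 centre oppose each other, together with β-hydride elimination competing with β-silyl elimination. The fallback takes the stereocentre out of the cyclisation substrate, so that the ligand alone decides C6, and sets C3 afterwards by a reagent-controlled reduction. It sets out from ynone 4. Anti-hydroiodination (NaI, AcOH, rt) should give (2Z)-2-iodo-6,6-dimethylocta-2,7-dien-4-one F1. Cross-metathesis with 9 under the conditions of step 6 should give (2Z,7E)-2-iodo-6,6-dimethyl-9-(trimethylsilyl)nona-2,7-dien-4-one F2. The silane-terminated Heck cyclisation of this achiral iodoenone under the conditions of step 7, with the BINAP enantiomer chosen for the required face, should give (4R)-4-ethenyl-3,5,5-trimethylcyclohex-2-en-1-one F3. Corey–Bakshi–Shibata reduction ((S)-Me-CBS oxazaborolidine, catecholborane, toluene, −78 °C), with the alkenyl side acting as the large group, should give (1R,4R)-4-ethenyl-3,5,5-trimethylcyclohex-2-en-1-ol F4. Silylation (TBSCl, imidazole, DMF) comes back to the route at 11.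

Step 8. What may go wrong is slow metathesis at a vinyl group flanked by the quaternary C1 and the substituted ring carbon, ending in catalyst decay and enone dimerisation. The fallback joins C8 with palladium instead of ruthenium, in a Heck alkenylation that brings C9 to C11 with the C9=C10 geometry already fixed. It sets out from 11. Heck coupling with ethyl (2E)-3-iodobut-2-enoate (Pd(OAc)2, Bu4NCl, K2CO3, DMF, 60 °C) should give ethyl (2E,4E)-5-[(1R,4R)-4-{[tert-butyl(dimethyl)silyl]oxy}-2,6,6-trimethylcyclohex-2-en-1-yl]-3-methylpenta-2,4-dienoate F5. Reduction with iBu2AlH (CH2Cl2, −78 °C) should give (2E,4E)-5-[(1R,4R)-4-{[tert-butyl(dimethyl)silyl]oxy}-2,6,6-trimethylcyclohex-2-en-1-yl]-3-methylpenta-2,4-dien-1-ol F6. Oxidation with MnO2 (CH2Cl2, rt) comes back to the route at 18, which also bypasses steps 9 and 10.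

Step 13. What may go wrong is incomplete second olefination, persistent Z-isomers at C11=C12 and C11'=C12', and base-induced migration of the ring double bond into conjugation. The fallback replaces the bis-ylide by a bis-phosphonate carbanion, whose Horner–Wadsworth–Emmons reaction is E-selective and whose phosphate by-product washes out with water. It sets out from diol 20. Bromination (PBr3, Et2O, −10 °C) should give (2E,4E,6E)-1,8-dibromo-2,7-dimethylocta-2,4,6-triene F7. Arbuzov reaction (P(OEt)3, 100 °C) should give tetraethyl [(2E,4E,6E)-2,7-dimethylocta-2,4,6-triene-1,8-diyl]bis(phosphonate) F8. Double olefination with 18 (NaH, THF, 0 °C to rt) comes back to the route at 23.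

Further compounds
F1 | step 7 | (2Z)-2-iodo-6,6-dimethylocta-2,7-dien-4-one | C/C(I)=C/C(=O)CC(C)(C)C=C
F2 | step 7 | (2Z,7E)-2-iodo-6,6-dimethyl-9-(trimethylsilyl)nona-2,7-dien-4-one | C/C(I)=C/C(=O)CC(C)(C)/C=C/C[Si](C)(C)C
F3 | step 7 | (4R)-4-ethenyl-3,5,5-trimethylcyclohex-2-en-1-one | CC1=CC(=O)CC(C)(C)[C@H]1C=C
F4 | step 7 | (1R,4R)-4-ethenyl-3,5,5-trimethylcyclohex-2-en-1-ol | CC1=C[C@H](O)CC(C)(C)[C@H]1C=C
F5 | step 8 | ethyl (2E,4E)-5-[(1R,4R)-4-{[tert-butyl(dimethyl)silyl]oxy}-2,6,6-trimethylcyclohex-2-en-1-yl]-3-methylpenta-2,4-dienoate | CC1=C[C@H](O[Si](C)(C)C(C)(C)C)CC(C)(C)[C@H]1/C=C/C(C)=C/C(=O)OCC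
F6 | step 8 | (2E,4E)-5-[(1R,4R)-4-{[tert-butyl(dimethyl)silyl]oxy}-2,6,6-trimethylcyclohex-2-en-1-yl]-3-methylpenta-2,4-dien-1-ol | CC1=C[C@H](O[Si](C)(C)C(C)(C)C)CC(C)(C)[C@H]1/C=C/C(C)=C/CO
F7 | step 13 | (2E,4E,6E)-1,8-dibromo-2,7-dimethylocta-2,4,6-triene | BrC/C(C)=C/C=C/C=C(C)/CBr
F8 | step 13 | tetraethyl [(2E,4E,6E)-2,7-dimethylocta-2,4,6-triene-1,8-diyl]bis(phosphonate) | CCOP(=O)(OCC)C/C(C)=C/C=C/C=C(C)/CP(=O)(OCC)OCC
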